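The pyrrole ring is cut at C3–C3a and at the N–C2 bond, and C2–Br is added last. This reduces the 4,5,6-tribromobenzo ring to 3,4,5-tribromoaniline, whose two ortho CH carbons (future C3a and C7) are symmetry-equivalent. It also makes the C3–SMe group the sulfur that a Gassman azasulfonium ylide carries. In one pot, the key step chlorinates the aniline nitrogen, aminates the sulfide and, through a [2,3]-sigmatropic shift of the ylide, bonds the SMe-bearing carbon (future C3) to the ortho carbon. Its precursor is the S-anilinosulfonium chloride made from the N-chloroaniline and (methylsulfanyl)acetaldehyde dimethyl acetal; dilute acid then closes N–C2.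

Key step: step 3

Remark: amino acetal 10 is acid-labile, so it is assumed to be carried into step 4 after a basic aqueous work-up without chromatography.

Step 1
Reactants: 1 2,6-dibromo-4-nitroaniline
Product: 2 1,2,3-tribromo-5-nitrobenzene
Conditions: t-BuONO, CuBr2, MeCN, 0 → 60 °C
Reagents that add atoms: copper dibromide CuBr2, Br[Cu]Br
Why: Sandmeyer-type bromodediazoniation under non-aqueous alkyl nitrite conditions suits this weakly basic, doubly ortho-substituted aniline, because the diazonium ion formed in situ is reduced by copper to the aryl radical, which takes bromine from CuBr2, and no water is present to give the phenol.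

Step 2
Reactants: 2 1,2,3-tribromo-5-nitrobenzene
Product: 3 3,4,5-tribromoaniline
Conditions: Fe powder, NH4Cl, EtOH–H2O, 80 °C
Reagents that add atoms: none
Why: Béchamp-type reduction by electron transfer from zerovalent iron should take the nitro group through the nitroso and hydroxylamine stages to the amine and leave the three C–Br bonds untouched, which catalytic hydrogenation would not guarantee.

Step 3
Reactants: 3 3,4,5-tribromoaniline; 4 (methylsulfanyl)acetaldehyde dimethyl acetal
Product: 10 3,4,5-tribromo-2-[2,2-dimethoxy-1-(methylsulfanyl)ethyl]aniline (racemic), via N-chloro-3,4,5-tribromoaniline 5 (not isolated), via azasulfonium chloride 6 (not isolated), via sulfilimine 7 (not isolated), via sulfonium ylide 8 (not isolated), via dienimine 9 (not isolated)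
Conditions: t-BuOCl (1.0 equiv), CH2Cl2, −70 °C; then 4, −70 °C; then Et3N, −70 °C → rt, then 40 °C
Reagents that add atoms: none
Why: This is the ortho-alkylation stage of the Gassman indole synthesis: t-BuOCl N-chlorinates 3 to 5, the sulfur of 4 displaces chloride from nitrogen to give 6, and Et3N removes HCl to give sulfilimine 7, which equilibrates by proton shift with carbon ylide 8. Ylide 8 should undergo a Sommelet–Hauser-type [2,3]-sigmatropic shift through a five-membered transition state in which the S–N bond breaks as the SMe-bearing carbanion carbon (future C3) bonds to the ortho ring carbon (future C3a), and dienimine 9 re-aromatises by a proton shift to 10. The closest known reaction type is the ortho-alkylation of anilines through N-aryl azasulfonium ylides, whose N-chloroaniline variant is the one suited to electron-poor anilines because their N-chloro derivatives persist at −70 °C. No ring is closed in this step; the pyrrole ring is closed in step 4. The new CH(SMe) carbon is formed racemic and needs no control because it becomes sp2 in step 4. The only selectivity required is the choice of ortho carbon, and the mirror symmetry of 3 removes it, since both ortho CH positions are equivalent and lead to the same 4,5,6-tribromo pattern; the final warming is included because the S–CH2 protons are not carbonyl-activated and the sulfilimine would otherwise be a resting state.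

Step 4
Reactants: 10 3,4,5-tribromo-2-[2,2-dimethoxy-1-(methylsulfanyl)ethyl]aniline (racemic)
Product: 12 4,5,6-tribromo-3-(methylsulfanyl)-1H-indole, via 2-methoxyindoline 11 (not isolated)
Conditions: 0.5 M aq HCl, Et2O–THF, rt; NaHCO3 work-up
Reagents that add atoms: none
Why: In this cyclisation stage of the Gassman indole synthesis, acid ionises the acetal, the ortho amino group captures the resulting carbon in a 5-exo-trig closure to give cyclic N,O-acetal 11, and elimination of the second methanol aromatises the ring, while dilute acid at room temperature should be too weak to trigger the acid-promoted shift of sulfur from C3 to C2.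

Step 5
Reactants: 12 4,5,6-tribromo-3-(methylsulfanyl)-1H-indole
Product: 13 2,4,5,6-tetrabromo-3-(methylsulfanyl)-1H-indole
Conditions: NBS (1.0 equiv), CH2Cl2, −78 → 0 °C, dark; aq Na2S2O3/NaHCO3 quench
Reagents that add atoms: N-bromosuccinimide, BrN(C1=O)C(=O)CC1
Why: In this electrophilic bromination of a 3-substituted indole, C3 is blocked, so bromine should go to C2 of the enamine-like C2=C3 bond (the cation at C3 is stabilised by sulfur) and proton loss restores the indole, while the tribrominated benzo ring with only C7–H free is too deactivated to compete.

Compound list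
1 | 2,6-dibromo-4-nitroaniline | Nc1c(Br)cc(cc1Br)[N+](=O)[O-] | starting material
2 | 1,2,3-tribromo-5-nitrobenzene | [O-][N+](=O)c1cc(Br)c(Br)c(Br)c1 | intermediate
3 | 3,4,5-tribromoaniline | Nc1cc(Br)c(Br)c(Br)c1 | intermediate
4 | (methylsulfanyl)acetaldehyde dimethyl acetal (1,1-dimethoxy-2-(methylsulfanyl)ethane) | CSCC(OC)OC | starting material
5 | N-chloro-3,4,5-tribromoaniline | ClNc1cc(Br)c(Br)c(Br)c1 | intermediate
6 | (2,2-dimethoxyethyl)(methyl)[(3,4,5-tribromophenyl)amino]sulfonium chloride (racemic at sulfur) | C[S+](CC(OC)OC)Nc1cc(Br)c(Br)c(Br)c1.[Cl-] | intermediate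
7 | S-(2,2-dimethoxyethyl)-S-methyl-N-(3,4,5-tribromophenyl)sulfilimine (racemic at sulfur) | CS(CC(OC)OC)=Nc1cc(Br)c(Br)c(Br)c1 | intermediate
8 | sulfonium ylide of 6, carbanion at the S–CH carbon next to the acetal (racemic at sulfur) | C[S+]([CH-]C(OC)OC)Nc1cc(Br)c(Br)c(Br)c1 | intermediate
9 | 3,4,5-tribromo-6-[2,2-dimethoxy-1-(methylsulfanyl)ethyl]cyclohexa-2,4-dien-1-imine (mixture of diastereomers) | CSC(C(OC)OC)C1C(=N)C=C(Br)C(Br)=C1Br | intermediate
10 | 3,4,5-tribromo-2-[2,2-dimethoxy-1-(methylsulfanyl)ethyl]aniline (racemic) | COC(OC)C(SC)c1c(N)cc(Br)c(Br)c1Br | intermediate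
11 | 4,5,6-tribromo-2-methoxy-3-(methylsulfanyl)-2,3-dihydro-1H-indole (mixture of diastereomers) | COC1Nc2cc(Br)c(Br)c(Br)c2C1SC | intermediate
12 | 4,5,6-tribromo-3-(methylsulfanyl)-1H-indole | CSc1c[nH]c2cc(Br)c(Br)c(Br)c12 | intermediate
13 | 2,4,5,6-tetrabromo-3-(methylsulfanyl)-1H-indole (achiral) | CSc1c(Br)[nH]c2cc(Br)c(Br)c(Br)c12 | target

Total step count: 5. Longest linear sequence: 5 steps (1 → 2 → 3 → 10 → 12 → 13).

Steps most likely to fail, in order of risk:

Step 3. Chlorine may move from nitrogen to a ring carbon (Orton-type rearrangement), or the deactivated N-chloroaniline may aminate the sulfide too slowly, so that the azasulfonium salt does not form cleanly. The fallback reverses the polarity of S–N bond formation and sets out from 3 and 4. Sulfide 4 would be oxidised with NaIO4 in MeOH–H2O at 0 °C to 1,1-dimethoxy-2-(methylsulfinyl)ethane F1. Oxalyl chloride in CH2Cl2 at −78 °C would then convert it into chloro(2,2-dimethoxyethyl)methylsulfonium chloride F2. Aniline 3 would be added to this electrophilic sulfur species at −78 °C, which should give azasulfonium chloride 6. There the fallback comes back to the route, and Et3N is added as in step 3.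

Step 5. Bromine may be transferred to sulfur instead of C2, followed by oxidation at sulfur, bromination of the S-methyl group, or loss or shift of the sulfanyl group from C3. The fallback places C2 at the carbonyl oxidation level from the start and makes C2–Br by deoxybromination, so no electrophilic bromine meets the thioether. It sets out from 5, generated from 3 as in step 3. Ethyl (methylsulfanyl)acetate at −70 °C should give (2-ethoxy-2-oxoethyl)(methyl)[(3,4,5-tribromophenyl)amino]sulfonium chloride F3. Et3N would then induce the same ylide rearrangement to ethyl 2-(2-amino-4,5,6-tribromophenyl)-2-(methylsulfanyl)acetate F4. Dilute HCl in ether should lactamise this to 4,5,6-tribromo-3-(methylsulfanyl)-1,3-dihydro-2H-indol-2-one F5 (Gassman oxindole synthesis). POBr3 in 1,2-dichloroethane at 80 °C should then convert the lactam, through its 2-hydroxyindole tautomer, directly into 13, where the fallback comes back to the route.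

Step 4. The sulfanyl group may shift from C3 to C2 under acid, or the sequence may stall before dehydration because the ring nitrogen is weakly nucleophilic. The fallback builds the indole without sulfur and introduces sulfur afterwards under non-protic conditions; it sets out from 3. Sugasawa ortho-chloroacetylation (BCl3, ClCH2CN, AlCl3, 1,2-dichloroethane, reflux; then aq HCl) should give 1-(2-amino-4,5,6-tribromophenyl)-2-chloroethan-1-one F6. NaBH4 in dioxane–H2O at reflux would reduce the ketone; the amine then closes onto the chloromethyl carbon and water is lost, giving 4,5,6-tribromo-1H-indole F7. C3-sulfenylation with N-(methylsulfanyl)phthalimide and catalytic MgBr2 in DMAc at 90 °C should give 12, where the fallback comes back to the route.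

Further compounds
F1 | step 3 | 1,1-dimethoxy-2-(methylsulfinyl)ethane (racemic at sulfur) | CS(=O)CC(OC)OC
F2 | step 3 | chloro(2,2-dimethoxyethyl)methylsulfonium chloride | C[S+](Cl)CC(OC)OC.[Cl-]
F3 | step 5 | (2-ethoxy-2-oxoethyl)(methyl)[(3,4,5-tribromophenyl)amino]sulfonium chloride | CCOC(=O)C[S+](C)Nc1cc(Br)c(Br)c(Br)c1.[Cl-]
F4 | step 5 | ethyl 2-(2-amino-4,5,6-tribromophenyl)-2-(methylsulfanyl)acetate (racemic) | CCOC(=O)C(SC)c1c(N)cc(Br)c(Br)c1Br
F5 | step 5 | 4,5,6-tribromo-3-(methylsulfanyl)-1,3-dihydro-2H-indol-2-one (racemic) | CSC1C(=O)Nc2cc(Br)c(Br)c(Br)c12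
F6 | step 4 | 1-(2-amino-4,5,6-tribromophenyl)-2-chloroethan-1-one | Nc1cc(Br)c(Br)c(Br)c1C(=O)CCl
F7 | step 4 | 4,5,6-tribromo-1H-indole | Brc1cc2[nH]ccc2c(Br)c1Br
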